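## Retrosynthetic overview

1. The target is two 2,3-cis-3,4-trans flavan units joined C4 (upper) to C6 (lower). The lower 4β-OH is introduced last by benzylic oxidation, and the interflavan bond is made by capture of an upper flavan-4-yl cation by ring A of the lower flavan-3-ol.
2. Each 2,3-cis-flavan-3-ol comes from its flavan-3-one (hydride anti to the 2-aryl group), and that from hydroboration of a flav-2-ene (2-aryl-4H-chromene), in which a chiral borane sets C2.
3. Ring C is closed at the flav-2-ene level by forming C2=C3 in an intramolecular titanium-alkylidene carbonyl olefination (olefinic-ester cyclization) of an aryl benzoate carrying an ortho-allyl group. The ester is made from one allylphenol (4) and the ring-B benzoic acid.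
4. Enabling feature: C2 of ring C bears only the ring oxygen O1, the ring-B aryl group and C3, so it is the latent acyl carbon of an aryl ester between the ring-A phenol oxygen and the ring-B acid. C3 and C4 are the inner carbons of an allyl group ortho to O1 on ring A, and the new enol ether is the handle from which C2, C3 and C4 are then set in turn.
5. Ring order: dioxole protecting ring on ring A (step 1), ring C of the lower unit (step 5), ring C of the upper unit (step 10), union of the two flavans (step 15).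

Key step: step 5

Remark (assumption on the chemistry): IpcBH2 made from (+)-α-pinene is taken to approach the flav-2-enes 7 and 14 with the facial sense it shows with 1-arylcycloalkenes, the ring oxygen O1 standing in for a ring CH2 group.

## Route

Step 1
Reactants: 1 pyrogallol
Product: 2 2,2-diphenyl-1,3-benzodioxol-4-ol
Conditions: Ph2CCl2, Ph2O, 175 °C
Reagents that add atoms: dichlorodiphenylmethane, ClC(Cl)(c1ccccc1)c1ccccc1
Why: Double nucleophilic substitution of the geminal dichloride by two adjacent hydroxyls (ketal formation) closes the dioxole and leaves the third hydroxyl, the later O1, free; both possible 1,2-pairs give the same product.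

Step 2
Reactants: 2 2,2-diphenyl-1,3-benzodioxol-4-ol
Product: 3 4-(allyloxy)-2,2-diphenyl-1,3-benzodioxole
Conditions: allyl bromide, K2CO3, acetone, reflux
Reagents that add atoms: allyl bromide, C=CCBr
Why: Williamson ether synthesis on the only free phenol.

Step 3
Reactants: 3 4-(allyloxy)-2,2-diphenyl-1,3-benzodioxole
Product: 4 5-allyl-2,2-diphenyl-1,3-benzodioxol-4-ol
Conditions: PhNEt2, 190 °C
Reagents that add atoms: none
Why: Aromatic Claisen rearrangement ([3,3]-sigmatropic shift, then tautomerisation) moves the allyl group to the one free ortho carbon, because the other ortho position carries the dioxole oxygen; this places C3 and C4 of ring C next to O1.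

Step 4
Reactants: 4 5-allyl-2,2-diphenyl-1,3-benzodioxol-4-ol; 5 3,4-bis(benzyloxy)benzoic acid
Product: 6 5-allyl-2,2-diphenyl-1,3-benzodioxol-4-yl 3,4-bis(benzyloxy)benzoate
Conditions: DCC, DMAP (cat.), CH2Cl2, rt
Reagents that add atoms: none
Why: Steglich esterification (DCC activation, acyl transfer by DMAP) acylates the hindered phenol and joins the ring-A and ring-B halves through O1–C2.

Step 5
Reactants: 6 5-allyl-2,2-diphenyl-1,3-benzodioxol-4-yl 3,4-bis(benzyloxy)benzoate
Product: 7 3',4'-bis(benzyloxy)-7,8-(diphenylmethylenedioxy)flav-2-ene (the 2-aryl-4H-chromene with a C2=C3 enol ether double bond)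
Conditions: CH3CHBr2, TiCl4, Zn, PbCl2 (cat.), TMEDA, THF–CH2Cl2, 0 → 65 °C, high dilution
Reagents that add atoms: none
Why: The reduced titanium ethylidene made from CH3CHBr2, TiCl4, Zn and PbCl2 exchanges with the terminal allyl double bond of 6 by [2+2] cycloaddition and cycloreversion (propene leaves), and the titanium alkylidene now on C3 adds across the ester C=O (C2) in a second [2+2] and collapses to the C2=C3 enol ether and a titanium oxo; the other order of events (ethylidenation of the ester, then ring-closing enol ether–olefin metathesis) ends in the same product. The closest known reaction type is the olefinic-ester cyclization under Takai–Utimoto conditions, which converts ω-alkenyl esters into six- and seven-membered cyclic enol ethers. Ring C is closed in the carbonyl-olefination (or metathesis) event itself as a six-membered ring in which C4, C4a, C8a and O1 are already held by ring A, so the alkylidene carbon C3 and the ester carbon C2 sit in a fixed 1,6-relationship on the ortho-disubstituted benzene. No stereocentre is formed; the step creates the trisubstituted enol ether whose two faces are told apart in step 6 (C2), after which C3 (step 8) and C4 (step 16) follow by relay. The selectivity needed is cyclization over simple ethylidenation of the ester and over isomerisation of the allyl group to a propenyl group (which would lead to a benzofuran); the rigid ortho tether, high dilution and the non-acidic, non-basic reagent should secure it, and benzyl ethers, the ketal and the electron-rich arenes are inert to the reagent.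

Step 6
Reactants: 7 3',4'-bis(benzyloxy)-7,8-(diphenylmethylenedioxy)flav-2-ene
Product: 9 (2R,3S)-3',4'-bis(benzyloxy)-7,8-(diphenylmethylenedioxy)flavan-3-ol (2,3-trans), via flavan-3-yl(isopinocampheyl)borane 8 (not isolated)
Conditions: IpcBH2 (from (+)-α-pinene), THF, −25 °C; then NaOH, H2O2, 0 °C → rt
Reagents that add atoms: hydrogen peroxide, OO (the oxygen of the 3-OH); monoisopinocampheylborane, C[C@H]1[C@H](B)C[C@@H]2C[C@H]1C2(C)C (its boron and terpene group are held only in 8 and leave again)
Why: Asymmetric hydroboration–oxidation: the chiral monoalkylborane adds H and B syn across the enol ether with boron on C3 (β to oxygen, distal to the aryl group), choosing the face as it does with 1-arylcycloalkenes (which give (1S,2R)-trans-2-arylcycloalkanols), and alkaline H2O2 replaces boron by OH with retention, so C2 (R) and C3 (S) are set together.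

Step 7
Reactants: 9 (2R,3S)-3',4'-bis(benzyloxy)-7,8-(diphenylmethylenedioxy)flavan-3-ol
Product: 10 (2R)-3',4'-bis(benzyloxy)-7,8-(diphenylmethylenedioxy)flavan-3-one
Conditions: Dess–Martin periodinane, CH2Cl2, rt
Reagents that add atoms: none
Why: Dess–Martin oxidation of the secondary alcohol under non-enolising conditions gives the flavan-3-one without touching the C2 stereocentre.

Step 8
Reactants: 10 (2R)-3',4'-bis(benzyloxy)-7,8-(diphenylmethylenedioxy)flavan-3-one
Product: 11 (2R,3R)-3',4'-bis(benzyloxy)-7,8-(diphenylmethylenedioxy)flavan-3-ol (2,3-cis)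
Conditions: LiBH(s-Bu)3, LiBr, THF, −78 °C
Reagents that add atoms: none
Why: The bulky hydride attacks the ketone on the face away from the 2-aryl group (equatorial attack), giving the axial 3-OH cis to the aryl group; this oxidation–reduction pair is the standard conversion of a 2,3-trans-flavan-3-ol into its 3-epimer.

Step 9
Reactants: 4 5-allyl-2,2-diphenyl-1,3-benzodioxol-4-ol; 12 4-(benzyloxy)benzoic acid
Product: 13 5-allyl-2,2-diphenyl-1,3-benzodioxol-4-yl 4-(benzyloxy)benzoate
Conditions: DCC, DMAP (cat.), CH2Cl2, rt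
Reagents that add atoms: none
Why: Steglich esterification, as in step 4.

Step 10
Reactants: 13 5-allyl-2,2-diphenyl-1,3-benzodioxol-4-yl 4-(benzyloxy)benzoate
Product: 14 4'-(benzyloxy)-7,8-(diphenylmethylenedioxy)flav-2-ene
Conditions: CH3CHBr2, TiCl4, Zn, PbCl2 (cat.), TMEDA, THF–CH2Cl2, 0 → 65 °C, high dilution
Reagents that add atoms: none
Why: The same olefinic-ester cyclization as in step 5 (alkylidene exchange at the allyl group, then intramolecular carbonyl olefination of the aryl ester) closes ring C of the upper unit by forming C2=C3.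

Step 11
Reactants: 14 4'-(benzyloxy)-7,8-(diphenylmethylenedioxy)flav-2-ene
Product: 16 (2R,3S)-4'-(benzyloxy)-7,8-(diphenylmethylenedioxy)flavan-3-ol (2,3-trans), via flavan-3-yl(isopinocampheyl)borane 15 (not isolated)
Conditions: IpcBH2 (from (+)-α-pinene), THF, −25 °C; then NaOH, H2O2, 0 °C → rt
Reagents that add atoms: hydrogen peroxide, OO (the oxygen of the 3-OH); monoisopinocampheylborane, C[C@H]1[C@H](B)C[C@@H]2C[C@H]1C2(C)C (its boron and terpene group are held only in 15 and leave again)
Why: Asymmetric hydroboration–oxidation as in step 6: syn addition with boron on C3, face chosen by the reagent, oxidation with retention, setting C2 (R) and C3 (S).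

Step 12
Reactants: 16 (2R,3S)-4'-(benzyloxy)-7,8-(diphenylmethylenedioxy)flavan-3-ol
Product: 17 (2R)-4'-(benzyloxy)-7,8-(diphenylmethylenedioxy)flavan-3-one
Conditions: Dess–Martin periodinane, CH2Cl2, rt
Reagents that add atoms: none
Why: Dess–Martin oxidation as in step 7.

Step 13
Reactants: 17 (2R)-4'-(benzyloxy)-7,8-(diphenylmethylenedioxy)flavan-3-one
Product: 18 (2R,3R)-4'-(benzyloxy)-7,8-(diphenylmethylenedioxy)flavan-3-ol (2,3-cis)
Conditions: LiBH(s-Bu)3, LiBr, THF, −78 °C
Reagents that add atoms: none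
Why: Hydride delivery anti to the 2-aryl group as in step 8 gives the 2,3-cis alcohol.

Step 14
Reactants: 18 (2R,3R)-4'-(benzyloxy)-7,8-(diphenylmethylenedioxy)flavan-3-ol
Product: 19 (2R,3R,4S)-4'-(benzyloxy)-4-(2-ethoxyethoxy)-7,8-(diphenylmethylenedioxy)flavan-3-ol (4β ether, 3,4-trans)
Conditions: DDQ, EtOCH2CH2OH, CH2Cl2, rt
Reagents that add atoms: 2-ethoxyethanol, CCOCCO
Why: DDQ abstracts hydride from benzylic C4 (cation stabilised by O1 in the ortho and O7 in the para position) and the alcohol adds on the face trans to the pseudo-axial 3-OH, the usual oxidative C4 activation of flavan-3-ols.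

Step 15
Reactants: 19 (2R,3R,4S)-4'-(benzyloxy)-4-(2-ethoxyethoxy)-7,8-(diphenylmethylenedioxy)flavan-3-ol; 11 (2R,3R)-3',4'-bis(benzyloxy)-7,8-(diphenylmethylenedioxy)flavan-3-ol (in excess)
Product: 20 protected biflavanoid: the (2R,3R,4R)-4'-(benzyloxy)-7,8-(diphenylmethylenedioxy)flavan-3-ol-4-yl unit bonded through C4 (4β) to C6 of (2R,3R)-3',4'-bis(benzyloxy)-7,8-(diphenylmethylenedioxy)flavan-3-ol
Conditions: TMSOTf (cat.), CH2Cl2, −78 °C
Reagents that add atoms: none
Why: TMSOTf ionises the 4-alkoxy group to the flavan-4-yl cation, and C6 of 11 (para to O1 and ortho to the dioxole oxygen on C7, whereas C5 is activated only by the oxygen on C8 and is flanked by C4) attacks in a Friedel–Crafts alkylation on the face trans to the 3-OH, setting C4 of the upper unit (4β, 3,4-trans) and the 4→6 linkage.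

Step 16
Reactants: 20 protected biflavanoid
Product: 21 protected biflavanoid 4-ol: as 20, with the lower unit now the (2R,3R,4S)-flavan-3,4-diol (4β-OH, 3,4-trans)
Conditions: DDQ, H2O, CH2Cl2, rt
Reagents that add atoms: water, O
Why: DDQ removes hydride from the only methylene attached to an oxygenated arene, C4 of the lower unit (the upper C4–H is a crowded diarylmethine that cannot reach the planar cation geometry), and water adds trans to the pseudo-axial 3-OH, setting the last stereocentre (benzylic oxidation with DDQ).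

Step 17
Reactants: 21 protected biflavanoid 4-ol
Product: 22 CNP0275688.1, (2R,3R,4S)-2-(3,4-dihydroxyphenyl)-6-[(2R,3R,4S)-3,7,8-trihydroxy-2-(4-hydroxyphenyl)chroman-4-yl]chromane-3,4,7,8-tetrol
Conditions: H2 (1 atm), Pd(OH)2/C, THF–MeOH, rt
Reagents that add atoms: none
Why: Hydrogenolysis cleaves the three aryl benzyl ethers and the two diphenylmethylene ketals, while under neutral conditions the secondary alcohols, the benzylic 4-OH, the interflavan C–C bond and all stereocentres should remain.

## Compound list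

1 | pyrogallol (benzene-1,2,3-triol) | Oc1cccc(O)c1O | starting material
2 | 2,2-diphenyl-1,3-benzodioxol-4-ol | Oc1cccc2c1OC(c1ccccc1)(c1ccccc1)O2 | intermediate
3 | 4-(allyloxy)-2,2-diphenyl-1,3-benzodioxole | C=CCOc1cccc2c1OC(c1ccccc1)(c1ccccc1)O2 | intermediate
4 | 5-allyl-2,2-diphenyl-1,3-benzodioxol-4-ol | Oc1c(CC=C)ccc2c1OC(c1ccccc1)(c1ccccc1)O2 | intermediate
5 | 3,4-bis(benzyloxy)benzoic acid | OC(=O)c1ccc(OCc2ccccc2)c(OCc2ccccc2)c1 | starting material
6 | 5-allyl-2,2-diphenyl-1,3-benzodioxol-4-yl 3,4-bis(benzyloxy)benzoate | O=C(Oc1c(CC=C)ccc2c1OC(c1ccccc1)(c1ccccc1)O2)c1ccc(OCc2ccccc2)c(OCc2ccccc2)c1 | intermediate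
7 | 3',4'-bis(benzyloxy)-7,8-(diphenylmethylenedioxy)flav-2-ene | O1C(c4ccc(OCc5ccccc5)c(OCc5ccccc5)c4)=CCc2ccc3OC(c4ccccc4)(c4ccccc4)Oc3c12 | intermediate
8 | [2,3-trans-3',4'-bis(benzyloxy)-7,8-(diphenylmethylenedioxy)flavan-3-yl](isopinocampheyl)borane, boron on C3 cis to H-2 | C[C@H]1[C@H](B[C@H]9Cc2ccc3OC(c4ccccc4)(c4ccccc4)Oc3c2O[C@@H]9c2ccc(OCc3ccccc3)c(OCc3ccccc3)c2)C[C@@H]2C[C@H]1C2(C)C | intermediate (not isolated)
9 | (2R,3S)-3',4'-bis(benzyloxy)-7,8-(diphenylmethylenedioxy)flavan-3-ol | O1[C@H](c4ccc(OCc5ccccc5)c(OCc5ccccc5)c4)[C@@H](O)Cc2ccc3OC(c4ccccc4)(c4ccccc4)Oc3c12 | intermediate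
10 | (2R)-3',4'-bis(benzyloxy)-7,8-(diphenylmethylenedioxy)flavan-3-one | O1[C@H](c4ccc(OCc5ccccc5)c(OCc5ccccc5)c4)C(=O)Cc2ccc3OC(c4ccccc4)(c4ccccc4)Oc3c12 | intermediate
11 | (2R,3R)-3',4'-bis(benzyloxy)-7,8-(diphenylmethylenedioxy)flavan-3-ol | O1[C@H](c4ccc(OCc5ccccc5)c(OCc5ccccc5)c4)[C@H](O)Cc2ccc3OC(c4ccccc4)(c4ccccc4)Oc3c12 | intermediate
12 | 4-(benzyloxy)benzoic acid | OC(=O)c1ccc(OCc2ccccc2)cc1 | starting material
13 | 5-allyl-2,2-diphenyl-1,3-benzodioxol-4-yl 4-(benzyloxy)benzoate | O=C(Oc1c(CC=C)ccc2c1OC(c1ccccc1)(c1ccccc1)O2)c1ccc(OCc2ccccc2)cc1 | intermediate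
14 | 4'-(benzyloxy)-7,8-(diphenylmethylenedioxy)flav-2-ene | O1C(c4ccc(OCc5ccccc5)cc4)=CCc2ccc3OC(c4ccccc4)(c4ccccc4)Oc3c12 | intermediate
15 | [2,3-trans-4'-(benzyloxy)-7,8-(diphenylmethylenedioxy)flavan-3-yl](isopinocampheyl)borane, boron on C3 cis to H-2 | C[C@H]1[C@H](B[C@H]9Cc2ccc3OC(c4ccccc4)(c4ccccc4)Oc3c2O[C@@H]9c2ccc(OCc3ccccc3)cc2)C[C@@H]2C[C@H]1C2(C)C | intermediate (not isolated)
16 | (2R,3S)-4'-(benzyloxy)-7,8-(diphenylmethylenedioxy)flavan-3-ol | O1[C@H](c4ccc(OCc5ccccc5)cc4)[C@@H](O)Cc2ccc3OC(c4ccccc4)(c4ccccc4)Oc3c12 | intermediate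
17 | (2R)-4'-(benzyloxy)-7,8-(diphenylmethylenedioxy)flavan-3-one | O1[C@H](c4ccc(OCc5ccccc5)cc4)C(=O)Cc2ccc3OC(c4ccccc4)(c4ccccc4)Oc3c12 | intermediate
18 | (2R,3R)-4'-(benzyloxy)-7,8-(diphenylmethylenedioxy)flavan-3-ol | O1[C@H](c4ccc(OCc5ccccc5)cc4)[C@H](O)Cc2ccc3OC(c4ccccc4)(c4ccccc4)Oc3c12 | intermediate
19 | (2R,3R,4S)-4'-(benzyloxy)-4-(2-ethoxyethoxy)-7,8-(diphenylmethylenedioxy)flavan-3-ol | O1[C@H](c4ccc(OCc5ccccc5)cc4)[C@H](O)[C@@H](OCCOCC)c2ccc3OC(c4ccccc4)(c4ccccc4)Oc3c12 | intermediate
20 | protected biflavanoid, upper unit (2R,3R,4R) with 4β bond to C6 of the lower (2R,3R)-flavan-3-ol | O1[C@H](c4ccc(OCc5ccccc5)cc4)[C@H](O)[C@@H](c4cc5C[C@@H](O)[C@@H](c7ccc(OCc8ccccc8)c(OCc8ccccc8)c7)Oc5c6OC(c7ccccc7)(c7ccccc7)Oc46)c2ccc3OC(c4ccccc4)(c4ccccc4)Oc3c12 | intermediate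
21 | protected biflavanoid 4-ol, upper unit (2R,3R,4R), lower unit (2R,3R,4S)-flavan-3,4-diol | O1[C@H](c4ccc(OCc5ccccc5)cc4)[C@H](O)[C@@H](c4cc5[C@H](O)[C@@H](O)[C@@H](c7ccc(OCc8ccccc8)c(OCc8ccccc8)c7)Oc5c6OC(c7ccccc7)(c7ccccc7)Oc46)c2ccc3OC(c4ccccc4)(c4ccccc4)Oc3c12 | intermediate
22 | CNP0275688.1, (2R,3R,4S)-2-(3,4-dihydroxyphenyl)-6-[(2R,3R,4S)-3,7,8-trihydroxy-2-(4-hydroxyphenyl)chroman-4-yl]chromane-3,4,7,8-tetrol | Oc1ccc([C@H]2Oc3c(ccc(O)c3O)[C@H](c3cc4c(c(O)c3O)O[C@H](c3ccc(O)c(O)c3)[C@H](O)[C@H]4O)[C@H]2O)cc1 | target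

## Step count and risks

Total step count: 17. Longest linear sequence: 12 steps (steps 1–3, then 9–17).

Steps most likely to fail:

**Step 16.** Hydride abstraction may not stay at C4 of the lower unit: H-2 next to the alkoxyaryl rings or the upper H-4 may compete, and the new benzylic alcohol may be oxidised on to the ketone. The fallback sets out from 11 and 19 and comes back at 21. The oxidation is moved in front of the union, where only one flavan is present: DDQ and water in CH2Cl2 should turn 11 into the (2R,3R,4S)-flavan-3,4-diol F1. Ether 19 is exchanged with BnSH and ZnI2 in CH2Cl2 at 0 °C into the 4β-benzylsulfanyl flavan-3-ol F2 (capture of the C4 cation by sulfur trans to the 3-OH). AgBF4 in THF at 0 °C should then ionise only the C–S bond of F2, and C6 of ring A of F1 captures the cation to give 21; the benzylic 4-OH of F1 is not activated by the thiophilic silver salt.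

**Step 5.** The titanium ethylidene may olefinate the ester without closing the ring, isomerise the allyl group into conjugation, or cleave the aryl ester reductively. The fallback sets out from 6 and comes back at 7, and separates the two events. Methylenation of the ester carbonyl with Cp2TiMe2 (toluene, 70 °C; Petasis methylenation) gives the 1-arylvinyl aryl ether F3. Ring-closing metathesis with the second-generation Grubbs catalyst (toluene, 80 °C) then forms C2=C3 with loss of ethylene.

**Step 6.** Facial discrimination by the chiral borane may be incomplete or of the opposite sense on an enol ether flanked by an aryl group, and the β-oxygenated borane may ring-open by elimination before oxidation. The fallback sets out from 7 and comes back at 11, and moves stereocontrol to the ketone stage. BH3·SMe2 in THF followed by NaOH/H2O2 gives the racemic trans-flavan-3-ol F4, and Dess–Martin periodinane gives the racemic flavan-3-one F5. Asymmetric hydrogenation with dynamic kinetic resolution (RuCl2(SDP)(DPEN), t-BuOK, i-PrOH, H2) then reduces one enantiomer while C2 epimerises through the enolate, giving the cis alcohol 11; the catalyst enantiomer used is the one that forms the (3R) carbinol.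

Further compounds
F1 | step 16 | (2R,3R,4S)-3',4'-bis(benzyloxy)-7,8-(diphenylmethylenedioxy)flavan-3,4-diol | O1[C@H](c4ccc(OCc5ccccc5)c(OCc5ccccc5)c4)[C@H](O)[C@@H](O)c2ccc3OC(c4ccccc4)(c4ccccc4)Oc3c12
F2 | step 16 | (2R,3S,4S)-4'-(benzyloxy)-4-(benzylsulfanyl)-7,8-(diphenylmethylenedioxy)flavan-3-ol (4β, 2,3-cis-3,4-trans) | O1[C@H](c4ccc(OCc5ccccc5)cc4)[C@H](O)[C@@H](SCc4ccccc4)c2ccc3OC(c4ccccc4)(c4ccccc4)Oc3c12
F3 | step 5 | 5-allyl-4-({1-[3,4-bis(benzyloxy)phenyl]vinyl}oxy)-2,2-diphenyl-1,3-benzodioxole | C=C(Oc1c(CC=C)ccc2c1OC(c1ccccc1)(c1ccccc1)O2)c1ccc(OCc2ccccc2)c(OCc2ccccc2)c1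
F4 | step 6 | racemic 2,3-trans-3',4'-bis(benzyloxy)-7,8-(diphenylmethylenedioxy)flavan-3-ol (both enantiomers) | O1[C@H](c4ccc(OCc5ccccc5)c(OCc5ccccc5)c4)[C@@H](O)Cc2ccc3OC(c4ccccc4)(c4ccccc4)Oc3c12.O1[C@@H](c4ccc(OCc5ccccc5)c(OCc5ccccc5)c4)[C@H](O)Cc2ccc3OC(c4ccccc4)(c4ccccc4)Oc3c12
F5 | step 6 | racemic 3',4'-bis(benzyloxy)-7,8-(diphenylmethylenedioxy)flavan-3-one (no configuration implied at C2) | O1C(c4ccc(OCc5ccccc5)c(OCc5ccccc5)c4)C(=O)Cc2ccc3OC(c4ccccc4)(c4ccccc4)Oc3c12
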